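## Structural features

The target is a 3,8''-linked biflavonoid. A flavanone (benzo ring A, heterocycle C, 4-hydroxyphenyl ring B) is bonded through its C3 to C8 of a flavone (benzo ring D, pyranone ring E, 4-hydroxyphenyl ring F), and the flavone 7-oxygen is a hydrogen sulfate. The only stereocentres are flavanone C2 (R) and C3 (S), adjacent and trans. C3 is alpha to the C4 ketone and can epimerise, and the C2–O1 bond can open by retro-oxa-Michael reaction in base, which racemises C2. The aryl sulfate monoester is acid-labile and hard to carry unprotected, the pyranone is opened by nucleophilic base, and only one of six phenolic oxygens may be sulfated. The real difficulty is twofold: the C3–C8 bond joins an sp3 methine to the most hindered carbon of ring D, flanked by O7 and the ring E oxygen, and O7 must be told apart from O5 and from the phenols of rings A, B and F. Ring D is a pentasubstituted phloroglucinol: C8 carries flavanone C3, C7 the sulfated oxygen, C6 a hydrogen, C5 a hydroxyl chelated to the C4 carbonyl, and C4a/C8a are fused to ring E. The key step uses exactly this pattern: when ring D is closed last by joining an ester carbon (future C7) to the methylene on pyranone C6 (future C8), O7 appears as the only unchelated phenol, O5 appears chelated, and the CH2–CH2 link between the two flavonoid units is present from the start as a succinate unit.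

## Logic of the disconnections

**26 back to 24.** The bonds cut are the four benzyl C–O bonds and the O–CH2 bond of the trichloroethyl sulfate diester. Masking every ring A, B and F phenol and the sulfate gives a neutral intermediate that tolerates the steps before it. The forward step must cleave both kinds of group in one reductive operation through 25 and leave C2–O1, the ring E alkene and both stereocentres alone.

**24 back to 23.** The cut is O1–C2 of ring C, the oxa-Michael retron. This removes ring C and both stereocentres and leaves an achiral triaryl enone. The forward step must add the phenol to one face of the enone under catalyst control, let C3 settle trans by protonation, and avoid racemisation through ring reopening.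

**23 back to 22.** Only the acetal C–O bond of the protecting group on the ring A oxygen is restored. The group keeps that oxygen from closing ring C before a chiral catalyst is present. The forward step needs acid that spares the sulfate diester and does not itself close the ring.

**22 back to 20 and 21.** The cut is the enone C=C bond (future flavanone C2–C3). Ring B is removed and a benzylic ketone methylene remains. The forward condensation must work at a methylene flanked by two crowded aryl groups without harming the sulfate diester.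

**20 back to 19.** The cut is the O7–S bond. Sulfation is placed here because 19 has exactly two free phenols and one of them is chelated. The forward step must be selective for O7 and fast, since the free 7-OH next to the side-chain ketone can cyclise to a benzofuran.

**19 back to 17.** The cut is C7–C8 of ring D. Ring D disappears and a 4-pyranone with two side arms remains, in which future C8 is a CH2 and future C7 an ester carbon. The gain is large: the hindered inter-unit bond is never made by coupling, and O5 and O7 need no protecting groups. The forward step must generate the vinylogous carbanion on the pyranone C6 methylene in preference to the aryl ketone enolate, with a base that does not open the pyranone.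

**17 back to 15.** The acyl–OMe bond of the beta-keto ester is traced to a dioxinone. The beta-keto ester is thus carried masked through the pyranone synthesis and released under neutral conditions. This avoids hydrolysing an ester on a base-sensitive pyranone and a second chain extension. The forward step is a thermal retro-cycloaddition with methanol capture.

**15 back to 9 and 13.** Two ring E bonds are cut: C4–C4a (C-acylation) and O1–C2 (addition of an enol oxygen to an ynone). The pyranone dissolves into a keto-dioxinone and an arylpropioloyl chloride. The forward step must acylate on carbon and close 6-endo-dig; only one ketone oxygen in 14 can do so, so only one pyranone is possible.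

**13 back to 12, and 12 back to 10 and 11.** The acid chloride comes from the acid, and the aryl–alkyne bond is cut to an aryl iodide and propiolic acid. This gives ring F and flavone C2–C4 in one coupling.

**9 back to 6 and 7.** The cut is the C–C bond between the future C8a carbonyl and the future C4a methylene. The dioxinone supplies four ring D carbons in one piece. The forward step is acylation of a dienolate at its terminal carbon by an activated acid that also contains a hindered ketone.

**6 back to 5, 4, 3, and then 1 and 2.** Protecting-group operations lead back to the trihydroxy keto acid, and the aryl–acyl bond is cut to phloroglucinol and succinic anhydride. The forward steps rely on the chelated ortho phenol being the last to alkylate.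

## Other disconnections considered

**Alternative 1:** The cut is the C2=C3 double bond of ring E. In the forward direction the acyl ylide A2 carries, on ring D, a C(=O)CH=PPh3 group next to a 4-benzyloxybenzoate ester on the neighbouring oxygen. On heating it would undergo an intramolecular Wittig olefination of the ester carbonyl, lose phosphine oxide and give the fully protected biflavonoid A1, one reductive step from the target.
- In its favour: the closure is neutral and thermal, so neither the flavanone nor the sulfate diester meets base. The ester Wittig route to chromones is an established reaction type; on mechanistic precedent this alternative is the better of the two. The position of the ring E oxygen is fixed by where the ester sits.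
- Against it here: A2 already contains the C3–C8 bond and both stereocentres, so the two real problems are only moved upstream. Its ring D must carry three different oxygen substituents plus the ylide. The ester carbonyl of an electron-rich, doubly ortho-substituted aryl benzoate is a slow Wittig acceptor, and long heating would test the epimerisable C3 centre.
- Comparison: on structure the chosen plan is simpler, because ring D arises from an open chain with O5 and O7 differentiated by chelation alone. On mechanism Alternative 1 is safer. On step economy the chosen plan should be shorter, since Alternative 1 carries chiral, base-sensitive material through the whole of the ring D and ring E work. The final unmasking is the same in both, a point of equality.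

**Alternative 2:** The cut is the C4–C4a bond of ring E. The (Z)-3-aryloxy-3-arylacrylic acid A4, attached to the ring D oxygen that becomes O1, would be activated as a mixed anhydride and acylate the one free ortho carbon of ring D. This Friedel–Crafts closure would give the 7-O-allyl biflavonoid A3.
- In its favour: ring D is the most electron-rich arene present and only one position can give a six-membered ring. Acid cannot open the flavanone by retro-oxa-Michael reaction, so for keeping the stereocentres intact during the key step it is better than a base-mediated closure. Cyclisation of aryloxycinnamic acids to flavones is a known reaction type.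
- Against it here: the 7-oxygen must travel as an allyl ether, because a sulfate diester would deactivate ring D, so deallylation and sulfation follow before the final unmasking. The enol ether of A4 is acid-labile and must keep its Z geometry. A4 again presupposes the C3–C8 bond, both stereocentres and three differentiated oxygens on ring D.
- Comparison: on structure the chosen plan avoids all oxygen differentiation. On mechanism Alternative 2 is the more predictable ring closure. On step economy it needs three steps after its key step against five here, which is in its favour, but more before it, because the hindered inter-unit bond must be made by other means.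

**Alternative 3:** The cut runs through ring C at C3–C4 and O1–C2. Salicylaldehyde A7 and an orthoformate would form a 4-methoxy ortho-quinone methide oxocarbenium ion inside a confined chiral Brønsted acid. This would add across the alkene of the (E)-8-styrylflavone A6 to give the all-trans 4-methoxyflavan A5.
- In its favour: it is the most convergent plan. C2 and C3 are set in one catalyst-controlled bond-forming event, and their trans relationship follows from the E alkene. On stereocontrol this is the better design, since the chosen plan sets C3 by thermodynamic protonation. The polarisation is right, because the 4-benzyloxyphenyl group stabilises positive charge at the carbon that becomes C2.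
- Against it here: the alkene is a stilbene with one di-ortho-substituted, carbonyl-conjugated aryl group, far from simple styrenes. A5 is at the wrong oxidation level, so ether hydrolysis and oxidation to the ketone must follow next to the epimerisable C3. A6 needs a flavone functionalised at C8 with O5 and O7 already differentiated, which is the problem the chosen plan avoids.
- Comparison: on structure both plans avoid joining an sp3 carbon to the hindered ring D position by coupling, but the alternative still needs a C8–C(sp2) coupling. On mechanism both key steps are untested on this substrate class, an equal risk. On step economy it has three steps after its key step against five, offset by a longer route to A6, so the two are about equal overall.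

Key step: step 10

Assumption: the hydrogen sulfate drawn for the target is taken as the acid form released from its ammonium salt by brief contact with a cold strongly acidic resin; aryl hydrogen sulfates hydrolyse on standing, so the ammonium salt 25 is the form to keep.

## Route

Step 1
Reactants: 1 phloroglucinol; 2 succinic anhydride
Product: 3 4-oxo-4-(2,4,6-trihydroxyphenyl)butanoic acid
Conditions: AlCl3 (3.5 equiv), CH2Cl2/MeNO2, 0 → 25 °C; ice, 2 M HCl
Reagents that add atoms: none
Why: Friedel–Crafts acylation of the electron-rich triol by the AlCl3-activated anhydride; the first acyl group deactivates the ring, so the reaction should stop at the mono-acylated gamma-keto acid. Nitromethane replaces the more hazardous nitrobenzene.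

Step 2
Reactants: 3 4-oxo-4-(2,4,6-trihydroxyphenyl)butanoic acid
Product: 4 benzyl 4-[2,4-bis(benzyloxy)-6-hydroxyphenyl]-4-oxobutanoate
Conditions: BnBr (3.15 equiv), K2CO3 (3.3 equiv), DMF, 25 °C
Reagents that add atoms: benzyl bromide, BrCc1ccccc1
Why: Williamson alkylation of the carboxylate, the para phenol and one ortho phenol; the remaining ortho phenol is hydrogen-bonded to the ketone and hindered, so it should be left free, as is usual for acylphloroglucinols.

Step 3
Reactants: 4 benzyl 4-[2,4-bis(benzyloxy)-6-hydroxyphenyl]-4-oxobutanoate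
Product: 5 benzyl 4-[2,4-bis(benzyloxy)-6-(methoxymethoxy)phenyl]-4-oxobutanoate
Conditions: CH2(OMe)2, AcCl, ZnBr2 (cat.), toluene, 25 °C; then 4, iPr2NEt, CH2Cl2, 0 → 40 °C
Reagents that add atoms: dimethoxymethane, COCOC (turned in the flask by acetyl chloride into chloromethyl methyl ether, COCCl, the alkylating agent)
Why: O-alkylation of the chelated phenol by the reactive chloromethyl ether under amine base; making the chloride in solution avoids handling the neat carcinogen and its bis(chloromethyl) ether impurity.

Step 4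
Reactants: 5 benzyl 4-[2,4-bis(benzyloxy)-6-(methoxymethoxy)phenyl]-4-oxobutanoate
Product: 6 4-[2,4-bis(benzyloxy)-6-(methoxymethoxy)phenyl]-4-oxobutanoic acid
Conditions: LiOH·H2O (3 equiv), THF/MeOH/H2O, 25 °C; 0.5 M HCl to pH 4, 0 °C
Reagents that add atoms: lithium hydroxide, [Li+].[OH-] (its oxygen becomes the acid OH)
Why: Saponification of the benzyl ester by acyl–oxygen cleavage; the ethers and the acetal are stable to hydroxide, the hindered aryl ketone is not attacked, and cold acidification to pH 4 keeps the acetal.

Step 5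
Reactants: 6 4-[2,4-bis(benzyloxy)-6-(methoxymethoxy)phenyl]-4-oxobutanoic acid; 7 2,2,6-trimethyl-4H-1,3-dioxin-4-one
Product: 9 6-{5-[2,4-bis(benzyloxy)-6-(methoxymethoxy)phenyl]-2,5-dioxopentyl}-2,2-dimethyl-4H-1,3-dioxin-4-one, via acylimidazole 8 (not isolated)
Conditions: 6, CDI (1.1 equiv), THF, 25 °C; 7 (2.5 equiv), LiN(SiMe3)2 (2.6 equiv), THF, −78 °C, add 8, −78 → −40 °C; aq NH4Cl
Reagents that add atoms: 1,1'-carbonyldiimidazole, O=C(n1ccnc1)n1ccnc1 (imidazole unit of intermediate 8 only)
Why: The lithium dienolate of 7 is acylated at its terminal carbon by the acylimidazole (vinylogous Claisen acylation, the standard entry to keto-dioxinones); excess dienolate absorbs the acidic product, and the 2,6-dioxygenated aryl ketone is too hindered to be attacked.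

Step 6
Reactants: 10 1-(benzyloxy)-4-iodobenzene; 11 propiolic acid
Product: 12 3-[4-(benzyloxy)phenyl]prop-2-ynoic acid
Conditions: PdCl2(PPh3)2 (2.5 mol%), 1,4-bis(diphenylphosphino)butane (5 mol%), DBU (2.2 equiv), DMSO, 25 °C; 1 M HCl
Reagents that add atoms: none
Why: Copper-free Sonogashira-type coupling: oxidative addition of the aryl iodide to zerovalent palladium formed in the flask, then alkynylation by the propiolate salt; at 25 °C the arylpropiolate should not decarboxylate.

Step 7
Reactants: 12 3-[4-(benzyloxy)phenyl]prop-2-ynoic acid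
Product: 13 3-[4-(benzyloxy)phenyl]prop-2-ynoyl chloride
Conditions: (COCl)2 (1.3 equiv), DMF (cat.), CH2Cl2, 0 → 25 °C; evaporate, use crude
Reagents that add atoms: oxalyl chloride, ClC(=O)C(=O)Cl
Why: Acid chloride formation through the chloroiminium salt of DMF; the low temperature and removal of HCl under vacuum limit hydrochlorination of the alkyne.

Step 8
Reactants: 9 6-{5-[2,4-bis(benzyloxy)-6-(methoxymethoxy)phenyl]-2,5-dioxopentyl}-2,2-dimethyl-4H-1,3-dioxin-4-one; 13 3-[4-(benzyloxy)phenyl]prop-2-ynoyl chloride
Product: 15 6-(6-[4-(benzyloxy)phenyl]-2-{3-[2,4-bis(benzyloxy)-6-(methoxymethoxy)phenyl]-3-oxopropyl}-4-oxo-4H-pyran-3-yl)-2,2-dimethyl-4H-1,3-dioxin-4-one, via C-acylated ynone 14 (not isolated)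
Conditions: MgCl2 (2 equiv), pyridine (2.5 equiv), CH2Cl2, 0 °C; 13 (1.2 equiv), 0 → 25 °C; DMAP (0.2 equiv), 25 °C
Reagents that add atoms: none
Why: Soft enolisation gives the magnesium chelate of the CH2 between the ketone and the dioxinone, which is C-acylated by 13; the enol oxygen of the only ketone that can reach then adds 6-endo-dig to the ynone (acylation–cyclisation 4-pyranone synthesis from a 1,3-dicarbonyl unit and an alkynoyl chloride). The dioxinone has no ketone oxygen, so only one pyranone can form, and the aryl ketone CH2 is not enolised under these conditions.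

Step 9
Reactants: 15 6-(6-[4-(benzyloxy)phenyl]-2-{3-[2,4-bis(benzyloxy)-6-(methoxymethoxy)phenyl]-3-oxopropyl}-4-oxo-4H-pyran-3-yl)-2,2-dimethyl-4H-1,3-dioxin-4-one
Product: 17 methyl 3-(6-[4-(benzyloxy)phenyl]-2-{3-[2,4-bis(benzyloxy)-6-(methoxymethoxy)phenyl]-3-oxopropyl}-4-oxo-4H-pyran-3-yl)-3-oxopropanoate, via acylketene 16 (not isolated)
Conditions: MeOH (10 equiv), toluene, 105 °C, sealed tube
Reagents that add atoms: methanol, CO
Why: Thermal retro-[4+2] reaction of the dioxinone expels acetone and gives the acylketene, which methanol captures as the beta-keto ester; the conditions are neutral, so the pyranone, the acetal and the benzyl ethers should be untouched.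

Step 10
Reactants: 17 methyl 3-(6-[4-(benzyloxy)phenyl]-2-{3-[2,4-bis(benzyloxy)-6-(methoxymethoxy)phenyl]-3-oxopropyl}-4-oxo-4H-pyran-3-yl)-3-oxopropanoate
Product: 19 2-[4-(benzyloxy)phenyl]-8-{2-[2,4-bis(benzyloxy)-6-(methoxymethoxy)phenyl]-2-oxoethyl}-5,7-dihydroxy-4H-chromen-4-one, via trione tautomer 18 (not isolated)
Conditions: LiN(SiMe3)2 (3.5 equiv), THF, −78 → 25 °C; AcOH (4 equiv), pH 6 phosphate buffer, 0 °C
Reagents that add atoms: none
Why: Proposed new method: the first equivalent of base turns the beta-keto ester into its chelated enolate, which also shields the C5 acyl ketone from aldol attack, and the second removes a proton from the CH2 on pyranone C6, the gamma position of a doubly vinylogous system (ring C4=O and the C5 acyl group), to give a 2-alkylidene-2H-pyran-4-olate. Its exocyclic carbon attacks the ester carbonyl in a 6-exo-trig Dieckmann closure of ring D (pyranone C5 and C6, the former CH2, the ester carbon, the keto ester CH2 and its ketone carbon), methoxide leaves, and trione 18 is deprotonated at once to the aromatic 5,7-diphenoxide, which makes the sequence irreversible. The closest known reaction types are the Claisen-type aromatisation of triketo ester polyanions to acylphloroglucinols and the acylation and aldol condensation of 2-alkyl-4-pyranone carbanions; their intramolecular combination on one pyranone is the untested part. No stereocentre is formed. The selectivity needed is attack by the C6 methylene carbon and not by the alpha carbon of the aryl ketone: that enolate is less favoured (hindered, twisted 2,6-dioxygenated aryl ketone), could only close a seven-membered ring reversibly, and exchanges protons with the vinylogous anion, so the aromatising six-ring path should drain the mixture. The amide base is non-nucleophilic, so the pyranone should not be opened before it has become a flavone, and the lithium methoxide set free late is a poor nucleophile toward the flavone polyanion. Work-up at pH 6 and below 5 °C is chosen to avoid acid-catalysed closure of the free 7-OH onto the side-chain ketone (benzofuran formation).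

Step 11
Reactants: 19 2-[4-(benzyloxy)phenyl]-8-{2-[2,4-bis(benzyloxy)-6-(methoxymethoxy)phenyl]-2-oxoethyl}-5,7-dihydroxy-4H-chromen-4-one
Product: 20 2-[4-(benzyloxy)phenyl]-8-{2-[2,4-bis(benzyloxy)-6-(methoxymethoxy)phenyl]-2-oxoethyl}-5-hydroxy-4-oxo-4H-chromen-7-yl 2,2,2-trichloroethyl sulfate
Conditions: crude 19, Cl3CCH2OSO2Cl (1.15 equiv), Et3N (1.2 equiv), DMAP (1.0 equiv), THF, 0 → 25 °C
Reagents that add atoms: 2,2,2-trichloroethyl chlorosulfate, ClS(=O)(=O)OCC(Cl)(Cl)Cl
Why: Sulfation of a phenol by the DMAP-activated chlorosulfate; the 7-OH is the more acidic and the only phenol not hydrogen-bonded to a carbonyl, so mono-sulfation at O7 is expected. The neutral diester masks the sulfate and removes the phenol that could form a benzofuran.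

Step 12
Reactants: 20 2-[4-(benzyloxy)phenyl]-8-{2-[2,4-bis(benzyloxy)-6-(methoxymethoxy)phenyl]-2-oxoethyl}-5-hydroxy-4-oxo-4H-chromen-7-yl 2,2,2-trichloroethyl sulfate; 21 4-(benzyloxy)benzaldehyde
Product: 22 2-[4-(benzyloxy)phenyl]-8-{(1E)-1-[2,4-bis(benzyloxy)-6-(methoxymethoxy)benzoyl]-2-[4-(benzyloxy)phenyl]ethenyl}-5-hydroxy-4-oxo-4H-chromen-7-yl 2,2,2-trichloroethyl sulfate
Conditions: 21 (1.5 equiv), piperidine (0.3 equiv), AcOH (0.6 equiv), toluene, 4 Å MS, 85 °C
Reagents that add atoms: none
Why: Knoevenagel-type condensation of the methylene flanked by the ketone and ring D with the aldehyde activated as its iminium ion; sieves drive the dehydration, and the buffered amine salt keeps free piperidine low for the sake of the sulfate diester. The E isomer (aroyl trans to the new aryl group) is expected as the less strained one, and the acetal on ring A prevents premature closure of ring C.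

Step 13
Reactants: 22 2-[4-(benzyloxy)phenyl]-8-{(1E)-1-[2,4-bis(benzyloxy)-6-(methoxymethoxy)benzoyl]-2-[4-(benzyloxy)phenyl]ethenyl}-5-hydroxy-4-oxo-4H-chromen-7-yl 2,2,2-trichloroethyl sulfate
Product: 23 2-[4-(benzyloxy)phenyl]-8-{(1E)-1-[2,4-bis(benzyloxy)-6-hydroxybenzoyl]-2-[4-(benzyloxy)phenyl]ethenyl}-5-hydroxy-4-oxo-4H-chromen-7-yl 2,2,2-trichloroethyl sulfate
Conditions: 2 M HCl, MeOH/THF (1:1), 25 °C
Reagents that add atoms: none
Why: Acid-catalysed acetal exchange with methanol frees the phenol; the sulfate diester and the benzyl ethers are stable to dilute acid, and room temperature should keep acid-catalysed closure of the freed hydroxychalcone slow.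

Step 14
Reactants: 23 2-[4-(benzyloxy)phenyl]-8-{(1E)-1-[2,4-bis(benzyloxy)-6-hydroxybenzoyl]-2-[4-(benzyloxy)phenyl]ethenyl}-5-hydroxy-4-oxo-4H-chromen-7-yl 2,2,2-trichloroethyl sulfate
Product: 24 2-[4-(benzyloxy)phenyl]-8-{(2R,3S)-5,7-bis(benzyloxy)-2-[4-(benzyloxy)phenyl]-4-oxo-3,4-dihydro-2H-chromen-3-yl}-5-hydroxy-4-oxo-4H-chromen-7-yl 2,2,2-trichloroethyl sulfate
Conditions: 9-amino-9-deoxy-epi-quinidine or 9-amino-9-deoxy-epi-quinine 3,5-bis(trifluoromethyl)phenyl thiourea (10 mol%, pseudoenantiomer chosen for the 2R configuration), toluene, −20 °C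
Reagents that add atoms: none
Why: Bifunctional catalysis of an intramolecular oxa-Michael addition: the quinuclidine nitrogen deprotonates the ring A phenol, the thiourea binds the ketone, and the phenoxide adds 6-endo-trig to one face of the enone, which sets C2 (R) under catalyst control. C3 is set by protonation of the enol and should equilibrate under the basic catalyst to the 2,3-trans (3S) isomer with both aryl groups equatorial. Both pseudoenantiomers are held ready, and the sense of induction is to be checked first on a model chalcone.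

Step 15
Reactants: 24 2-[4-(benzyloxy)phenyl]-8-{(2R,3S)-5,7-bis(benzyloxy)-2-[4-(benzyloxy)phenyl]-4-oxo-3,4-dihydro-2H-chromen-3-yl}-5-hydroxy-4-oxo-4H-chromen-7-yl 2,2,2-trichloroethyl sulfate
Product: 26 8-[(2R,3S)-5,7-dihydroxy-2-(4-hydroxyphenyl)-4-oxo-3,4-dihydro-2H-chromen-3-yl]-5-hydroxy-2-(4-hydroxyphenyl)-4-oxo-4H-chromen-7-yl hydrogen sulfate, via ammonium sulfate salt 25 (not isolated)
Conditions: 10% Pd/C, HCO2NH4 (12 equiv), MeOH/THF, 25 °C; filter; Dowex 50W (H+ form), MeOH/H2O, 0 °C
Reagents that add atoms: ammonium formate, [NH4+].[O-]C=O (ammonium counter-ion of intermediate 25 only)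
Why: Catalytic transfer hydrogenolysis cleaves the four benzyl ethers, and the same system reduces the trichloroethyl group with beta-elimination to release the sulfate monoester as its ammonium salt. At room temperature the flavone alkene, the ketones and the C2–O1 bond should survive, the stereocentres are not touched, and the cold acidic resin exchanges ammonium for a proton.

## Compound list

1 | phloroglucinol | Oc1cc(O)cc(O)c1 | starting material
2 | succinic anhydride | O=C1CCC(=O)O1 | starting material
3 | 4-oxo-4-(2,4,6-trihydroxyphenyl)butanoic acid | O=C(O)CCC(=O)c1c(O)cc(O)cc1O | intermediate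
4 | benzyl 4-[2,4-bis(benzyloxy)-6-hydroxyphenyl]-4-oxobutanoate | O=C(CCC(=O)c1c(O)cc(OCc2ccccc2)cc1OCc1ccccc1)OCc1ccccc1 | intermediate
5 | benzyl 4-[2,4-bis(benzyloxy)-6-(methoxymethoxy)phenyl]-4-oxobutanoate | COCOc1cc(OCc2ccccc2)cc(OCc2ccccc2)c1C(=O)CCC(=O)OCc1ccccc1 | intermediate
6 | 4-[2,4-bis(benzyloxy)-6-(methoxymethoxy)phenyl]-4-oxobutanoic acid | COCOc1cc(OCc2ccccc2)cc(OCc2ccccc2)c1C(=O)CCC(=O)O | intermediate
7 | 2,2,6-trimethyl-4H-1,3-dioxin-4-one | CC1=CC(=O)OC(C)(C)O1 | starting material
8 | 1-{4-[2,4-bis(benzyloxy)-6-(methoxymethoxy)phenyl]-4-oxobutanoyl}imidazole | COCOc1cc(OCc2ccccc2)cc(OCc2ccccc2)c1C(=O)CCC(=O)n1ccnc1 | intermediate (not isolated)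
9 | 6-{5-[2,4-bis(benzyloxy)-6-(methoxymethoxy)phenyl]-2,5-dioxopentyl}-2,2-dimethyl-4H-1,3-dioxin-4-one | COCOc1cc(OCc2ccccc2)cc(OCc2ccccc2)c1C(=O)CCC(=O)CC1=CC(=O)OC(C)(C)O1 | intermediate
10 | 1-(benzyloxy)-4-iodobenzene | Ic1ccc(OCc2ccccc2)cc1 | starting material
11 | propiolic acid | C#CC(=O)O | starting material
12 | 3-[4-(benzyloxy)phenyl]prop-2-ynoic acid | O=C(O)C#Cc1ccc(OCc2ccccc2)cc1 | intermediate
13 | 3-[4-(benzyloxy)phenyl]prop-2-ynoyl chloride | O=C(Cl)C#Cc1ccc(OCc2ccccc2)cc1 | intermediate
14 | 6-{1-[3-(4-benzyloxyphenyl)prop-2-ynoyl]-5-[2,4-bis(benzyloxy)-6-(methoxymethoxy)phenyl]-2,5-dioxopentyl}-2,2-dimethyl-4H-1,3-dioxin-4-one (drawn as the triketo form) | COCOc1cc(OCc2ccccc2)cc(OCc2ccccc2)c1C(=O)CCC(=O)C(C(=O)C#Cc1ccc(OCc2ccccc2)cc1)C1=CC(=O)OC(C)(C)O1 | intermediate (not isolated)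
15 | 6-(6-[4-(benzyloxy)phenyl]-2-{3-[2,4-bis(benzyloxy)-6-(methoxymethoxy)phenyl]-3-oxopropyl}-4-oxo-4H-pyran-3-yl)-2,2-dimethyl-4H-1,3-dioxin-4-one | COCOc1cc(OCc2ccccc2)cc(OCc2ccccc2)c1C(=O)CCc1oc(-c2ccc(OCc3ccccc3)cc2)cc(=O)c1C1=CC(=O)OC(C)(C)O1 | intermediate
16 | 3-(6-[4-(benzyloxy)phenyl]-2-{3-[2,4-bis(benzyloxy)-6-(methoxymethoxy)phenyl]-3-oxopropyl}-4-oxo-4H-pyran-3-yl)-3-oxoprop-1-en-1-one (acylketene) | COCOc1cc(OCc2ccccc2)cc(OCc2ccccc2)c1C(=O)CCc1oc(-c2ccc(OCc3ccccc3)cc2)cc(=O)c1C(=O)C=C=O | intermediate (not isolated)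
17 | methyl 3-(6-[4-(benzyloxy)phenyl]-2-{3-[2,4-bis(benzyloxy)-6-(methoxymethoxy)phenyl]-3-oxopropyl}-4-oxo-4H-pyran-3-yl)-3-oxopropanoate | COCOc1cc(OCc2ccccc2)cc(OCc2ccccc2)c1C(=O)CCc1oc(-c2ccc(OCc3ccccc3)cc2)cc(=O)c1C(=O)CC(=O)OC | intermediate
18 | 2-[4-(benzyloxy)phenyl]-8-{2-[2,4-bis(benzyloxy)-6-(methoxymethoxy)phenyl]-2-oxoethyl}-6,8-dihydro-4H-chromene-4,5,7-trione | COCOc1cc(OCc2ccccc2)cc(OCc2ccccc2)c1C(=O)CC1C(=O)CC(=O)c2c1oc(-c1ccc(OCc3ccccc3)cc1)cc2=O | intermediate (not isolated)
19 | 2-[4-(benzyloxy)phenyl]-8-{2-[2,4-bis(benzyloxy)-6-(methoxymethoxy)phenyl]-2-oxoethyl}-5,7-dihydroxy-4H-chromen-4-one | COCOc1cc(OCc2ccccc2)cc(OCc2ccccc2)c1C(=O)Cc1c(O)cc(O)c2c(=O)cc(-c3ccc(OCc4ccccc4)cc3)oc12 | intermediate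
20 | 2-[4-(benzyloxy)phenyl]-8-{2-[2,4-bis(benzyloxy)-6-(methoxymethoxy)phenyl]-2-oxoethyl}-5-hydroxy-4-oxo-4H-chromen-7-yl 2,2,2-trichloroethyl sulfate | COCOc1cc(OCc2ccccc2)cc(OCc2ccccc2)c1C(=O)Cc1c(OS(=O)(=O)OCC(Cl)(Cl)Cl)cc(O)c2c(=O)cc(-c3ccc(OCc4ccccc4)cc3)oc12 | intermediate
21 | 4-(benzyloxy)benzaldehyde | O=Cc1ccc(OCc2ccccc2)cc1 | starting material
22 | 2-[4-(benzyloxy)phenyl]-8-{(1E)-1-[2,4-bis(benzyloxy)-6-(methoxymethoxy)benzoyl]-2-[4-(benzyloxy)phenyl]ethenyl}-5-hydroxy-4-oxo-4H-chromen-7-yl 2,2,2-trichloroethyl sulfate | COCOc1cc(OCc2ccccc2)cc(OCc2ccccc2)c1C(=O)/C(=C/c1ccc(OCc2ccccc2)cc1)c1c(OS(=O)(=O)OCC(Cl)(Cl)Cl)cc(O)c2c(=O)cc(-c3ccc(OCc4ccccc4)cc3)oc12 | intermediate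
23 | 2-[4-(benzyloxy)phenyl]-8-{(1E)-1-[2,4-bis(benzyloxy)-6-hydroxybenzoyl]-2-[4-(benzyloxy)phenyl]ethenyl}-5-hydroxy-4-oxo-4H-chromen-7-yl 2,2,2-trichloroethyl sulfate | Oc1cc(OCc2ccccc2)cc(OCc2ccccc2)c1C(=O)/C(=C/c1ccc(OCc2ccccc2)cc1)c1c(OS(=O)(=O)OCC(Cl)(Cl)Cl)cc(O)c2c(=O)cc(-c3ccc(OCc4ccccc4)cc3)oc12 | intermediate
24 | 2-[4-(benzyloxy)phenyl]-8-{(2R,3S)-5,7-bis(benzyloxy)-2-[4-(benzyloxy)phenyl]-4-oxo-3,4-dihydro-2H-chromen-3-yl}-5-hydroxy-4-oxo-4H-chromen-7-yl 2,2,2-trichloroethyl sulfate | O=C1c2c(OCc3ccccc3)cc(OCc3ccccc3)cc2O[C@@H](c2ccc(OCc3ccccc3)cc2)[C@@H]1c1c(OS(=O)(=O)OCC(Cl)(Cl)Cl)cc(O)c2c(=O)cc(-c3ccc(OCc4ccccc4)cc3)oc12 | intermediate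
25 | ammonium 8-[(2R,3S)-5,7-dihydroxy-2-(4-hydroxyphenyl)-4-oxo-3,4-dihydro-2H-chromen-3-yl]-5-hydroxy-2-(4-hydroxyphenyl)-4-oxo-4H-chromen-7-yl sulfate | [NH4+].O=C1c2c(O)cc(O)cc2O[C@@H](c2ccc(O)cc2)[C@@H]1c1c(OS(=O)(=O)[O-])cc(O)c2c(=O)cc(-c3ccc(O)cc3)oc12 | intermediate (not isolated)
26 | 8-[(2R,3S)-5,7-dihydroxy-2-(4-hydroxyphenyl)-4-oxo-3,4-dihydro-2H-chromen-3-yl]-5-hydroxy-2-(4-hydroxyphenyl)-4-oxo-4H-chromen-7-yl hydrogen sulfate | O=C1c2c(O)cc(O)cc2O[C@@H](c2ccc(O)cc2)[C@@H]1c1c(OS(=O)(=O)O)cc(O)c2c(=O)cc(-c3ccc(O)cc3)oc12 | target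

## Step count and least certain steps

Total step count: 15. Longest linear sequence: 13 steps (steps 1 to 5 and 8 to 15); steps 6 and 7 form the side branch to 13.

**Step 10 (key step).** What is most likely to go wrong is failure of the carbon–carbon bond formation itself: the ester is attached to an enolate and is a weak electrophile, so the vinylogous carbanion may only exchange protons, or the polyanion may drift into ring opening and reclosure of the pyranone. A second hazard is dehydrative closure of the new 7-OH onto the side-chain ketone during work-up. The fallback uses only established reaction types; it sets out from 6 (with 13) and returns at 19.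
- 6 is extended through its acylimidazole with KO2CCH2CO2Me/MgCl2/Et3N to methyl 6-[2,4-bis(benzyloxy)-6-(methoxymethoxy)phenyl]-3,6-dioxohexanoate F1.
- F1 is C-acylated with 13 (MgCl2, pyridine) and closed to methyl 6-[4-(benzyloxy)phenyl]-2-{3-[2,4-bis(benzyloxy)-6-(methoxymethoxy)phenyl]-3-oxopropyl}-4-oxo-4H-pyran-3-carboxylate F2, the classical pyranone synthesis from a beta-keto ester and an arylpropioloyl chloride.
- The carbanion of the CH2 on the pyranone (LiN(SiMe3)2, 2.2 equiv, −78 °C) is acetylated with N-methoxy-N-methylacetamide to methyl 6-[4-(benzyloxy)phenyl]-2-{1-[2,4-bis(benzyloxy)-6-(methoxymethoxy)phenyl]-1,4-dioxopentan-3-yl}-4-oxo-4H-pyran-3-carboxylate F3.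
- LiN(iPr)2 (2.5 equiv) then closes the methyl ketone enolate onto the ring ester, a Dieckmann cyclisation of a delta-keto ester to a cyclohexane-1,3-dione that aromatises to 19.

Ring D is then closed at C5–C6 instead of C7–C8 and the electrophilic ester is no longer attached to an enolate. The step count from 6 is the same; the price is an intermolecular acylation at a secondary carbanion in the presence of a second enolisable ketone.

**Step 8.** The acylation may go to oxygen, chloride or pyridine may add to the ynoyl chloride before C-acylation, or the 6-endo closure may stall with the dioxinone substituent next to the reacting enol. The fallback sets out from 6 and returns at 17; it replaces the masked keto ester by a plain ester and extends the chain afterwards.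
- 6 is converted with CDI and KO2CCH2CO2CH2CH=CH2/MgCl2/Et3N into prop-2-en-1-yl 6-[2,4-bis(benzyloxy)-6-(methoxymethoxy)phenyl]-3,6-dioxohexanoate F4.
- Acylation with 13 and closure gives prop-2-en-1-yl 6-[4-(benzyloxy)phenyl]-2-{3-[2,4-bis(benzyloxy)-6-(methoxymethoxy)phenyl]-3-oxopropyl}-4-oxo-4H-pyran-3-carboxylate F5.
- Pd(PPh3)4 and morpholine remove the allyl group under neutral conditions to give 6-[4-(benzyloxy)phenyl]-2-{3-[2,4-bis(benzyloxy)-6-(methoxymethoxy)phenyl]-3-oxopropyl}-4-oxo-4H-pyran-3-carboxylic acid F6.
- CDI followed by KO2CCH2CO2Me/MgCl2/Et3N gives 17.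

**Step 12.** The sulfate diester may be lost through attack of the amine on the trichloroethyl group or on sulfur at 85 °C, and the condensation itself may be slow at the crowded methylene. The fallback sets out from 19 and returns at 22; it keeps the sulfate out of the condensation.
- Allyl bromide and K2CO3 in acetone give 7-(allyloxy)-2-[4-(benzyloxy)phenyl]-8-{2-[2,4-bis(benzyloxy)-6-(methoxymethoxy)phenyl]-2-oxoethyl}-5-hydroxy-4H-chromen-4-one F7; the chelated 5-OH should stay free.
- Condensation with 21 under forcing piperidine conditions gives 7-(allyloxy)-2-[4-(benzyloxy)phenyl]-8-{(1E)-1-[2,4-bis(benzyloxy)-6-(methoxymethoxy)benzoyl]-2-[4-(benzyloxy)phenyl]ethenyl}-5-hydroxy-4H-chromen-4-one F8.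
- Pd(PPh3)4 and morpholine give 2-[4-(benzyloxy)phenyl]-8-{(1E)-1-[2,4-bis(benzyloxy)-6-(methoxymethoxy)benzoyl]-2-[4-(benzyloxy)phenyl]ethenyl}-5,7-dihydroxy-4H-chromen-4-one F9.
- Sulfation as in step 11 gives 22.

**Step 14.** Facial selectivity may be poor on so crowded an enone, and any selectivity may erode through reversible ring opening; equilibration of C3 to trans may also be incomplete. The fallback sets out from 23 and returns at 24: closure with NaOAc in EtOH gives the racemic trans compound, a 1:1 mixture of 24 and its enantiomer 2-[4-(benzyloxy)phenyl]-8-{(2S,3R)-5,7-bis(benzyloxy)-2-[4-(benzyloxy)phenyl]-4-oxo-3,4-dihydro-2H-chromen-3-yl}-5-hydroxy-4-oxo-4H-chromen-7-yl 2,2,2-trichloroethyl sulfate F10. Preparative chromatography on a chiral stationary phase delivers 24, and F10 can be returned to the racemate by base-induced ring opening and reclosure.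

**Step 15.** Ammonia released from the formate may open the flavanone through the ring B phenol once it is freed, which would racemise C2; over-reduction of the ring E alkene is a lesser concern. The fallback sets out from 24 and returns at 25; it separates the two unmaskings so that no base is present when the phenols are free.
- Zn dust and HCO2NH4 in MeOH at 0 °C remove only the trichloroethyl group and give ammonium 2-[4-(benzyloxy)phenyl]-8-{(2R,3S)-5,7-bis(benzyloxy)-2-[4-(benzyloxy)phenyl]-4-oxo-3,4-dihydro-2H-chromen-3-yl}-5-hydroxy-4-oxo-4H-chromen-7-yl sulfate F11.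
- H2 (1 atm) over Pd/C in MeOH/THF without amine then removes the benzyl ethers to give 25.

## Further compounds

F1 | step 10 | methyl 6-[2,4-bis(benzyloxy)-6-(methoxymethoxy)phenyl]-3,6-dioxohexanoate | COCOc1cc(OCc2ccccc2)cc(OCc2ccccc2)c1C(=O)CCC(=O)CC(=O)OC
F2 | step 10 | methyl 6-[4-(benzyloxy)phenyl]-2-{3-[2,4-bis(benzyloxy)-6-(methoxymethoxy)phenyl]-3-oxopropyl}-4-oxo-4H-pyran-3-carboxylate | COCOc1cc(OCc2ccccc2)cc(OCc2ccccc2)c1C(=O)CCc1oc(-c2ccc(OCc3ccccc3)cc2)cc(=O)c1C(=O)OC
F3 | step 10 | methyl 6-[4-(benzyloxy)phenyl]-2-{1-[2,4-bis(benzyloxy)-6-(methoxymethoxy)phenyl]-1,4-dioxopentan-3-yl}-4-oxo-4H-pyran-3-carboxylate | COCOc1cc(OCc2ccccc2)cc(OCc2ccccc2)c1C(=O)CC(C(C)=O)c1oc(-c2ccc(OCc3ccccc3)cc2)cc(=O)c1C(=O)OC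
F4 | step 8 | prop-2-en-1-yl 6-[2,4-bis(benzyloxy)-6-(methoxymethoxy)phenyl]-3,6-dioxohexanoate | COCOc1cc(OCc2ccccc2)cc(OCc2ccccc2)c1C(=O)CCC(=O)CC(=O)OCC=C
F5 | step 8 | prop-2-en-1-yl 6-[4-(benzyloxy)phenyl]-2-{3-[2,4-bis(benzyloxy)-6-(methoxymethoxy)phenyl]-3-oxopropyl}-4-oxo-4H-pyran-3-carboxylate | COCOc1cc(OCc2ccccc2)cc(OCc2ccccc2)c1C(=O)CCc1oc(-c2ccc(OCc3ccccc3)cc2)cc(=O)c1C(=O)OCC=C
F6 | step 8 | 6-[4-(benzyloxy)phenyl]-2-{3-[2,4-bis(benzyloxy)-6-(methoxymethoxy)phenyl]-3-oxopropyl}-4-oxo-4H-pyran-3-carboxylic acid | COCOc1cc(OCc2ccccc2)cc(OCc2ccccc2)c1C(=O)CCc1oc(-c2ccc(OCc3ccccc3)cc2)cc(=O)c1C(=O)O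
F7 | step 12 | 7-(allyloxy)-2-[4-(benzyloxy)phenyl]-8-{2-[2,4-bis(benzyloxy)-6-(methoxymethoxy)phenyl]-2-oxoethyl}-5-hydroxy-4H-chromen-4-one | COCOc1cc(OCc2ccccc2)cc(OCc2ccccc2)c1C(=O)Cc1c(OCC=C)cc(O)c2c(=O)cc(-c3ccc(OCc4ccccc4)cc3)oc12
F8 | step 12 | 7-(allyloxy)-2-[4-(benzyloxy)phenyl]-8-{(1E)-1-[2,4-bis(benzyloxy)-6-(methoxymethoxy)benzoyl]-2-[4-(benzyloxy)phenyl]ethenyl}-5-hydroxy-4H-chromen-4-one | COCOc1cc(OCc2ccccc2)cc(OCc2ccccc2)c1C(=O)/C(=C/c1ccc(OCc2ccccc2)cc1)c1c(OCC=C)cc(O)c2c(=O)cc(-c3ccc(OCc4ccccc4)cc3)oc12
F9 | step 12 | 2-[4-(benzyloxy)phenyl]-8-{(1E)-1-[2,4-bis(benzyloxy)-6-(methoxymethoxy)benzoyl]-2-[4-(benzyloxy)phenyl]ethenyl}-5,7-dihydroxy-4H-chromen-4-one | COCOc1cc(OCc2ccccc2)cc(OCc2ccccc2)c1C(=O)/C(=C/c1ccc(OCc2ccccc2)cc1)c1c(O)cc(O)c2c(=O)cc(-c3ccc(OCc4ccccc4)cc3)oc12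
F10 | step 14 | 2-[4-(benzyloxy)phenyl]-8-{(2S,3R)-5,7-bis(benzyloxy)-2-[4-(benzyloxy)phenyl]-4-oxo-3,4-dihydro-2H-chromen-3-yl}-5-hydroxy-4-oxo-4H-chromen-7-yl 2,2,2-trichloroethyl sulfate | O=C1c2c(OCc3ccccc3)cc(OCc3ccccc3)cc2O[C@H](c2ccc(OCc3ccccc3)cc2)[C@H]1c1c(OS(=O)(=O)OCC(Cl)(Cl)Cl)cc(O)c2c(=O)cc(-c3ccc(OCc4ccccc4)cc3)oc12
F11 | step 15 | ammonium 2-[4-(benzyloxy)phenyl]-8-{(2R,3S)-5,7-bis(benzyloxy)-2-[4-(benzyloxy)phenyl]-4-oxo-3,4-dihydro-2H-chromen-3-yl}-5-hydroxy-4-oxo-4H-chromen-7-yl sulfate | [NH4+].O=C1c2c(OCc3ccccc3)cc(OCc3ccccc3)cc2O[C@@H](c2ccc(OCc3ccccc3)cc2)[C@@H]1c1c(OS(=O)(=O)[O-])cc(O)c2c(=O)cc(-c3ccc(OCc4ccccc4)cc3)oc12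
A1 | alternative 1 | (2R,3S)-pentabenzyl biflavonoid 7-O-(2,2,2-trichloroethyl) sulfate, product of the ester Wittig closure | O=C1c2c(OCc3ccccc3)cc(OCc3ccccc3)cc2O[C@@H](c2ccc(OCc3ccccc3)cc2)[C@@H]1c1c(OS(=O)(=O)OCC(Cl)(Cl)Cl)cc(OCc2ccccc2)c2c(=O)cc(-c3ccc(OCc4ccccc4)cc3)oc12
A2 | alternative 1 | acyl ylide: ring D bearing C(=O)CH=PPh3 beside a 4-benzyloxybenzoate ester, attached to C3 of the (2R,3S)-tribenzyl flavanone | O=C1c2c(OCc3ccccc3)cc(OCc3ccccc3)cc2O[C@@H](c2ccc(OCc3ccccc3)cc2)[C@@H]1c1c(OS(=O)(=O)OCC(Cl)(Cl)Cl)cc(OCc2ccccc2)c(C(=O)C=P(c2ccccc2)(c2ccccc2)c2ccccc2)c1OC(=O)c1ccc(OCc2ccccc2)cc1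
A3 | alternative 2 | (2R,3S)-pentabenzyl 7-O-allyl biflavonoid, product of the acylative closure | O=C1c2c(OCc3ccccc3)cc(OCc3ccccc3)cc2O[C@@H](c2ccc(OCc3ccccc3)cc2)[C@@H]1c1c(OCC=C)cc(OCc2ccccc2)c2c(=O)cc(-c3ccc(OCc4ccccc4)cc3)oc12
A4 | alternative 2 | (Z)-3-aryloxy-3-[4-(benzyloxy)phenyl]acrylic acid on the ring D oxygen of the (2R,3S)-tribenzyl flavanone | O=C1c2c(OCc3ccccc3)cc(OCc3ccccc3)cc2O[C@@H](c2ccc(OCc3ccccc3)cc2)[C@@H]1c1c(OCC=C)cc(OCc2ccccc2)cc1O/C(=C\C(=O)O)c1ccc(OCc2ccccc2)cc1
A5 | alternative 3 | all-trans 4-methoxyflavan bearing the flavone at C3, product of the cycloaddition | CO[C@H]1c2c(OCc3ccccc3)cc(OCc3ccccc3)cc2O[C@@H](c2ccc(OCc3ccccc3)cc2)[C@@H]1c1c(OS(=O)(=O)OCC(Cl)(Cl)Cl)cc(OCc2ccccc2)c2c(=O)cc(-c3ccc(OCc4ccccc4)cc3)oc12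
A6 | alternative 3 | 5-(benzyloxy)-2-[4-(benzyloxy)phenyl]-8-[(E)-2-(4-benzyloxyphenyl)ethenyl]-4-oxo-4H-chromen-7-yl 2,2,2-trichloroethyl sulfate | O=c1cc(-c2ccc(OCc3ccccc3)cc2)oc2c(/C=C/c3ccc(OCc4ccccc4)cc3)c(OS(=O)(=O)OCC(Cl)(Cl)Cl)cc(OCc3ccccc3)c12
A7 | alternative 3 | 2,4-bis(benzyloxy)-6-hydroxybenzaldehyde | O=Cc1c(O)cc(OCc2ccccc2)cc1OCc1ccccc1
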